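Target in Thursday's run reaches 0.213 M at 4.2 h, which is 35.5 % of the substrate charged, and the readings have nearly stopped rising. Monday's run, with a charge 2.50 times smaller, stands at 36.7 % at the same time, and Sunday's run adds 0.212 M to the target it was charged with, against 0.213 M made in Thursday's run. So the share made at that time reads about the same at both charges and with target already present.

| flask | substrate | coupling partner | free catalyst | target | time |
|---|---|---|---|---|---|
| Thursday's | 0.600 M | 0.600 M | 0.00300 M |  |  |
| Monday's | 0.240 M | 0.240 M | 0.00300 M |  |  |
| Sunday's | 0.600 M | 0.600 M | 0.00300 M | 0.180 M |  |
| Tuesday's | 0.600 M | 1.80 M | 0.00300 M |  |  |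
| Wednesday's | 0.600 M | 0.600 M | 0.0120 M |  | 4.2 h |

- Thursday's run (time / h: [target] / M): 0.70: 0.101; 1.4: 0.159; 2.1: 0.191; 2.8: 0.206; 3.5: 0.204; 4.2: 0.213
- Monday's run (time / h: [target] / M): 0.70: 0.045; 1.4: 0.065; 2.1: 0.070; 2.8: 0.081; 3.5: 0.085; 4.2: 0.088
- Sunday's run (time / h: [target] / M): 0.70: 0.282; 1.4: 0.344; 2.1: 0.365; 2.8: 0.377; 3.5: 0.394; 4.2: 0.392
- Tuesday's run (time / h: [target] / M): 0.70: 0.236; 1.4: 0.347; 2.1: 0.399; 2.8: 0.425; 3.5: 0.438; 4.2: 0.454

(standard deviation of a reading: 0.003 M)

- the power of [substrate] that the first rate follows, about the charge of the Thursday's run; measure it at two percent of substrate made into target (one fixed amount of target, the same in the runs compared)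
- the power of [coupling partner] that the first rate follows, about the charge of the Thursday's run; measure it at two percent of substrate made into target
- target in the Wednesday's run at 4.2 h, as a share of the substrate charged

- Overall: substrate + coupling partner -> target, with free catalyst as catalyst.
- Constant volume, constant temperature.
- An order is taken over about fifteen percent of the charge, up and down.

Of the questions I reckon the last, where Wednesday's flask has 4.00 times Thursday's catalyst. The quantity I carry is the odds of the flask: target made over substrate unmade at 4.2 h, which for Thursday's run is 0.550.

I can solve two extreme flasks in my head. In the first, the catalyst dies on a clock, the rate goes with the catalyst and with the unmade share, and nothing else is lost, so at a given time the logarithm of the unmade share grows in step with the catalyst charge: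

Thursday's logarithm 0.439, multiplied by 4.00, gives 1.76, so the share is 82.7 %.

In the second, the catalyst lives, the rate goes with the catalyst and the coupling partner, and the partner leaks away by a first-order side loss. Coupling and leak then share the partner in a fixed ratio, and with substrate 0.600 M and partner 0.600 M charged equally in Thursday's flask, as in Wednesday's, substrate unmade equals partner lost once such a flask has stopped, so the odds, here a selectivity factor, grow in step with the catalyst. In powers of ten, that adds a fixed step:

−0.260 plus 0.602 gives 0.342, so the odds are 2.20 and the share is 68.8 %.

Both extremes are matched to the same Thursday reading, so that reading can't choose between them. I expect a flask with both losses at work to lie between the two shares. I take the middle on the scale of the odds, which gives 76.4 %.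

The forecast gives 0.12 and 0.88 for the powers and 82 % for Wednesday's flask, higher than my share, reasoning “The stall is therefore time-based catalyst death”.

The simulation gives powers of 0.15 and 0.91, and Wednesday's run gives 70.4 %, which is below my middle and above the lower extreme.

    free catalyst + substrate → loaded catalyst + by-product (871.2 M⁻¹ h⁻¹)
    loaded catalyst + coupling partner → target + free catalyst (135.0 M⁻¹ h⁻¹)
    coupling partner → lost reagent (0.5724 h⁻¹)
    free catalyst → spent catalyst (1.238 h⁻¹)

The coupling partner is lost by itself with a constant of 0.572 h⁻¹. Wednesday's odds come to 2.38, which is 4.32 times Thursday's reading for 4.00 times the catalyst. In Sunday's run, charged with the same 0.00300 M of free catalyst as Thursday's, the target made over the substrate unmade at 4.2 h reads 0.546.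

(The data were generated by integration with constants of no real substance.)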